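The route rests on cutting the C7–C8 bond (germacranolide numbering) of the ten-membered ring by a retro-Claisen step. The precursor 21 is a twelve-membered allyl dienyl ether. In it the future C9 oxygen bridges C9 and C13, C8 is an exocyclic methylene, and C11=C7 lies in a butenolide. Heating triggers one [3,3] shift. This shift contracts the 12-ring to the 10-ring, forms C7–C8, sets C7 cis to C6, unveils the exocyclic C11=C13 methylene of the lactone, and turns the ring oxygen into the C9 ketone. It exploits the 1,5-relation between O9 and C13 across C9–C8–C7–C11=C13 and the cis lactone fusion. C8, C9 and both esters follow by relay.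

Key step: step 14

Remarks:
- Germacranolide numbering is used throughout: ring C1–C10, lactone carbons C11–C13, C14 on C10, C15 on C4, and primes for the epoxy acid.
- Assumption: aldehyde 1 is bought as a catalogue compound.
- Compounds 9, 11 and 13–16 are epimer mixtures at the phosphonate carbon, which is lost in step 10. Lactol 20 is an anomer mixture. These centres are left open in the SMILES.

Step 1
Reactants: 1 3-[(4-methoxybenzyl)oxy]propanal
Product: 2 1-({[(3Z)-4-iodopent-3-en-1-yl]oxy}methyl)-4-methoxybenzene
Conditions: EtPPh3I, n-BuLi, THF, rt; I2, −78 °C; NaHMDS, −20 °C; then 1, −78 → −20 °C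
Reagents that add atoms: ethyltriphenylphosphonium iodide CC[P+](c1ccccc1)(c1ccccc1)c1ccccc1.[I-]; iodine II
Why: The Stork–Zhao-type Wittig olefination with the α-iodoethylidene ylide is kinetically Z-selective, so iodine ends cis to the C2 chain and the later C3=C4 (Z) geometry is fixed here.

Step 2
Reactants: 2 (Z)-vinyl iodide; 3 (S)-epichlorohydrin
Product: 6 (2S)-2-{(2Z)-5-[(4-methoxybenzyl)oxy]-2-methylpent-2-en-1-yl}oxirane, via alkenyllithium 4 (not isolated), via chlorohydrin 5 (not isolated)
Conditions: t-BuLi (2 equiv), Et2O, −78 °C; BF3·OEt2, 3, −78 °C; crude, K2CO3, MeOH, rt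
Reagents that add atoms: none
Why: Iodine–lithium exchange keeps the alkene geometry, the BF3-assisted SN2 opening takes place at the unsubstituted epoxide carbon so that C6 keeps the configuration of 3, and an intramolecular Williamson displacement of chloride then closes the new epoxide.

Step 3
Reactants: 6 epoxide
Product: 7 (3S,5Z)-8-[(4-methoxybenzyl)oxy]-5-methylocta-1,5-dien-3-ol
Conditions: Me3SI, n-BuLi, THF, −10 °C → rt
Reagents that add atoms: trimethylsulfonium iodide C[S+](C)C.[I-]
Why: Dimethylsulfonium methylide opens the terminal epoxide carbon and β-elimination of dimethyl sulfide follows (one-carbon epoxide-to-allylic-alcohol homologation), which should leave C6 untouched.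

Step 4
Reactants: 8 ethyl 2-[bis(2,2,2-trifluoroethoxy)phosphoryl]propanoate
Product: 9 2-[bis(2,2,2-trifluoroethoxy)phosphoryl]propanoic acid
Conditions: Me3SnOH, 1,2-dichloroethane, 80 °C; dilute HCl wash
Reagents that add atoms: trimethyltin hydroxide C[Sn](C)(C)O
Why: This mild tin-hydroxide ester hydrolysis should cleave the carboxylic ethyl ester and spare the hydroxide-labile trifluoroethyl phosphonate esters.

Step 5
Reactants: 9 phosphono acid; 10 2-methylenepropane-1,3-diol (excess)
Product: 11 2-(hydroxymethyl)prop-2-en-1-yl 2-[bis(2,2,2-trifluoroethoxy)phosphoryl]propanoate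
Conditions: EDC·HCl, DMAP (cat.), CH2Cl2, 0 °C → rt
Reagents that add atoms: none
Why: Steglich-type carbodiimide esterification with an excess of the symmetric diol should stop at the mono-ester.

Step 6
Reactants: 7 allylic alcohol; 11 hydroxy ester
Product: 13 mixed diisopropylsilyl bis-ether (silaketal) of 7 (at O6) and 11 (at O12), via chlorosilane 12 (not isolated)
Conditions: iPr2SiCl2, imidazole, CH2Cl2, 0 °C, 7 first; then 11, rt
Reagents that add atoms: dichlorodiisopropylsilane CC(C)[Si](Cl)(Cl)C(C)C
Why: In this stepwise silylation (temporary silicon tether) the hindered secondary alcohol stops at the monochlorosilane, which the primary alcohol 11 then caps.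

Step 7
Reactants: 13 silaketal diene
Product: 14 (4S)-2,2-diisopropyl-4,7-dihydro-1,3,2-dioxasilepine carrying the (2Z)-5-(PMB-oxy)-2-methylpent-2-enyl chain at C4 (= C6) and the CH2O-phosphonopropionate at C6 (= C11)
Conditions: Grubbs II (cat.), CH2Cl2, reflux
Reagents that add atoms: none
Why: In this silicon-tethered ring-closing metathesis the seven-membered ring can hold only a cis alkene, so C12 ends cis to C6 and C13 trans to it, while the trisubstituted C3=C4 alkene stays inert.

Step 8
Reactants: 14 PMB ether
Product: 15 primary alcohol (C1–OH) of 14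
Conditions: DDQ, CH2Cl2–pH 7 buffer, 0 °C
Reagents that add atoms: none
Why: Oxidative PMB cleavage with DDQ is neutral and should leave the silaketal, the phosphonate and the alkenes untouched.

Step 9
Reactants: 15 alcohol
Product: 16 β,γ-unsaturated aldehyde (C1 = CHO) of 15
Conditions: Dess–Martin periodinane, NaHCO3, CH2Cl2, 0 °C
Reagents that add atoms: none
Why: The buffered Dess–Martin oxidation is mild enough to keep the C3=C4 alkene out of conjugation, and 16 is used at once.

Step 10
Reactants: 16 aldehyde phosphonate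
Product: 17 bicyclic twelve-membered macrolactone C9(=O)–O–C13 with 1(10)Z and 3Z alkenes, O6 and O12 still tied by iPr2Si (6S)
Conditions: K2CO3, 18-crown-6, PhMe (1 mM, slow addition), −20 → 0 °C
Reagents that add atoms: none
Why: The intramolecular Still–Gennari variant of the Horner–Wadsworth–Emmons reaction eliminates fast from the syn adduct of the trifluoroethyl phosphonate, which should give the (Z)-2-methylenoate without any acyl activation that could isomerise it.

Step 11
Reactants: 17 macrolactone
Product: 18 twelve-membered allyl dienyl ether (C9=C8H2 in place of C9=O)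
Conditions: Tebbe reagent, pyridine, THF–PhMe, −40 °C → rt; aq. NaOH
Reagents that add atoms: Tebbe reagent (written as Cp2Ti=CH2·ClAlMe2) C=[Ti](C1C=CC=C1)C1C=CC=C1.C[Al](C)Cl
Why: Tebbe methylenation acts on the only carbonyl group in the molecule, works below room temperature so that no rearrangement starts, and pyridine ties up the aluminium Lewis acid.

Step 12
Reactants: 18 silaketal dienyl ether
Product: 19 macrocyclic diol (6S; C6–OH and C12H2–OH cis on C7=C11)
Conditions: TBAF, THF, 0 °C; pH 7 work-up, Et3N-washed silica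
Reagents that add atoms: none
Why: Fluoride desilylation is basic, so the acid-sensitive dienyl ether should survive.

Step 13
Reactants: 19 diol
Product: 21 α,γ-bridged butenolide macrocycle (6S): twelve-membered ring C9–O–C13–C11=C7–C6–C5–C4=C3–C2–C1=C10 with exocyclic C8H2, via lactol 20 (not isolated)
Conditions: activated MnO2, NaHCO3, CH2Cl2, rt
Reagents that add atoms: none
Why: Manganese dioxide oxidises the primary allylic alcohol first, the cis C6–OH traps the enal as a lactol, and a second allylic oxidation gives the butenolide under non-acidic conditions.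

Step 14
Reactants: 21 butenolide macrocycle
Product: 22 (6S,7S)-9-oxogermacra-1(10)Z,3Z,11(13)-trien-12,6-olide (C8 = CH2)
Conditions: PhMe (2 mM, degassed), BHT (cat.), silanised sealed tube, 110 °C
Reagents that add atoms: none
Why: This is a concerted suprafacial [3,3]-sigmatropic (Claisen) rearrangement of the array C8=C9–O–C13–C11=C7, in which the C8–C7 σ-bond forms while O–C13 breaks, so that O, C13 and C11 leave the ring and C8 enters it (12 → 10). The closest known reaction types are the methylenation–Claisen sequence of allylic lactones and the ring-contracting Claisen rearrangement of macrolide ketene acetals, and here the acceptor on C11 (position 5 of the array) and the diene donor on C9 should both lower the barrier. The ten-membered ring closes transannularly through a six-centre chair- or boat-like array bridged by the seven-atom chain C10–C1–C2–C3–C4–C5–C6, and because C8 is a CH2 group both arrays give the same product. The only new stereocentre, C7, is set by C6: the flat butenolide carries C5 on one face and the short chain lets C8 reach C7 only from that face, so C5 and C8 end cis (cis-fused lactone, 6S,7S), which is the opposite of what an untethered nucleophile would give. The step needs periselectivity over a [1,5]-hydrogen shift from C2 to C8 in the (Z)-diene and freedom from acid, and the electronic acceleration, the silanised glass, the dilution and BHT serve these needs. Both Z alkenes are spectators, the α-methylene lactone appears directly, and the former ring oxygen becomes the C9 enone carbonyl.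

Step 15
Reactants: 22 enone lactone
Product: 24 (6S,7R,8R)-8-hydroxy-9-oxogermacra-1(10)Z,3Z,11(13)-trien-12,6-olide, via potassium enolate 23 (not isolated)
Conditions: KHMDS, THF, −78 °C; 2-(phenylsulfonyl)-3-phenyloxaziridine, −78 °C; NH4Cl
Reagents that add atoms: 2-(phenylsulfonyl)-3-phenyloxaziridine O=S(=O)(N1OC1c1ccccc1)c1ccccc1
Why: In this Davis oxidation of the kinetic cross-conjugated enolate, C7–H eclipses the enolate plane (A1,3 strain) and the oxidant should attack the peripheral face opposite the ring bond C7–C6, which corresponds to 8R.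

Step 16
Reactants: 24 α-hydroxy enone
Product: 25 (6S,7R,8R,9S)-8,9-dihydroxygermacra-1(10)Z,3Z,11(13)-trien-12,6-olide
Conditions: Zn(BH4)2, Et2O–CH2Cl2, −40 → −20 °C
Reagents that add atoms: none
Why: In this chelation-controlled 1,2-reduction zinc bridges O8 and O9 and hydride comes from the face opposite C7, which should give the erythro (ring-cis) diol with 9S and leave the α-methylene lactone alone.

Step 17
Reactants: 25 diol
Product: 26 9-O-acetate of 25 (free C8–OH)
Conditions: AcCl (1.1 equiv), 2,4,6-collidine, CH2Cl2, −78 → −40 °C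
Reagents that add atoms: acetyl chloride CC(=O)Cl
Why: Kinetic acylation should take the allylic C9–OH, because C8–OH is shielded by the branched C7 and the lactone ring.

Step 18
Reactants: 27 tiglic acid
Product: 28 (E)-2-methylbut-2-en-1-ol
Conditions: LiAlH4, Et2O, 0 °C → rt
Reagents that add atoms: none
Why: Hydride reduction of the acid gives the allylic alcohol with the E alkene unchanged.

Step 19
Reactants: 28 allylic alcohol
Product: 29 [(2R,3R)-2,3-dimethyloxiran-2-yl]methanol
Conditions: Ti(OiPr)4 (cat.), D-(−)-DIPT (cat.), t-BuOOH, 4 Å MS, CH2Cl2, −20 °C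
Reagents that add atoms: tert-butyl hydroperoxide CC(C)(C)OO
Why: In the Sharpless asymmetric epoxidation the D-(−)-tartrate catalyst delivers oxygen to the face that gives the (2R,3R)-epoxide, and syn addition keeps the two methyl groups cis.

Step 20
Reactants: 29 epoxy alcohol
Product: 30 (2S,3R)-2,3-dimethyloxirane-2-carboxylic acid
Conditions: TEMPO (cat.), PhI(OAc)2, MeCN–H2O, rt
Reagents that add atoms: water O
Why: The oxoammonium (TEMPO) oxidation runs through the aldehyde hydrate and does not touch the stereocentres, so the descriptor at C2′ changes only by priority.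

Step 21
Reactants: 26 hydroxy acetate; 30 epoxy acid
Product: 32 CNP0188864.1 (target), via mixed anhydride 31 (not isolated)
Conditions: 30, 2,4,6-Cl3C6H2COCl, Et3N, PhMe, rt; then 26, DMAP, rt
Reagents that add atoms: none
Why: Yamaguchi esterification should acylate the hindered C8–OH with the α-quaternary acid without touching any stereocentre, the epoxide or the acetate.

Compound list
1 | 3-[(4-methoxybenzyl)oxy]propanal | O=CCCOCc1ccc(OC)cc1 | starting material
2 | 1-({[(3Z)-4-iodopent-3-en-1-yl]oxy}methyl)-4-methoxybenzene | C/C(I)=C/CCOCc1ccc(OC)cc1 | intermediate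
3 | (S)-epichlorohydrin | ClC[C@@H]1CO1 | starting material
4 | (Z)-alkenyllithium from 2 (Li in place of I) | C/C([Li])=C/CCOCc1ccc(OC)cc1 | intermediate
5 | (2S,4Z)-1-chloro-7-[(4-methoxybenzyl)oxy]-4-methylhept-4-en-2-ol | ClC[C@@H](O)C/C(C)=C\CCOCc1ccc(OC)cc1 | intermediate
6 | (2S)-2-{(2Z)-5-[(4-methoxybenzyl)oxy]-2-methylpent-2-en-1-yl}oxirane | C1O[C@H]1C/C(C)=C\CCOCc1ccc(OC)cc1 | intermediate
7 | (3S,5Z)-8-[(4-methoxybenzyl)oxy]-5-methylocta-1,5-dien-3-ol | C=C[C@@H](O)C/C(C)=C\CCOCc1ccc(OC)cc1 | intermediate
8 | ethyl 2-[bis(2,2,2-trifluoroethoxy)phosphoryl]propanoate | CCOC(=O)C(C)P(=O)(OCC(F)(F)F)OCC(F)(F)F | starting material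
9 | 2-[bis(2,2,2-trifluoroethoxy)phosphoryl]propanoic acid | OC(=O)C(C)P(=O)(OCC(F)(F)F)OCC(F)(F)F | intermediate
10 | 2-methylenepropane-1,3-diol | C=C(CO)CO | starting material
11 | 2-(hydroxymethyl)prop-2-en-1-yl 2-[bis(2,2,2-trifluoroethoxy)phosphoryl]propanoate | C=C(CO)COC(=O)C(C)P(=O)(OCC(F)(F)F)OCC(F)(F)F | intermediate
12 | chloro(diisopropyl)silyl ether of 7 | C=C[C@@H](O[Si](Cl)(C(C)C)C(C)C)C/C(C)=C\CCOCc1ccc(OC)cc1 | intermediate
13 | mixed diisopropylsilyl bis-ether of 7 and 11 | C=C[C@@H](O[Si](C(C)C)(C(C)C)OCC(=C)COC(=O)C(C)P(=O)(OCC(F)(F)F)OCC(F)(F)F)C/C(C)=C\CCOCc1ccc(OC)cc1 | intermediate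
14 | (4S)-dihydrodioxasilepine with PMB-protected side chain and phosphonopropionate | CC(C)[Si]1(C(C)C)OCC(COC(=O)C(C)P(=O)(OCC(F)(F)F)OCC(F)(F)F)=C[C@H](C/C(C)=C\CCOCc2ccc(OC)cc2)O1 | intermediate
15 | primary alcohol from 14 | CC(C)[Si]1(C(C)C)OCC(COC(=O)C(C)P(=O)(OCC(F)(F)F)OCC(F)(F)F)=C[C@H](C/C(C)=C\CCO)O1 | intermediate
16 | β,γ-unsaturated aldehyde from 15 | CC(C)[Si]1(C(C)C)OCC(COC(=O)C(C)P(=O)(OCC(F)(F)F)OCC(F)(F)F)=C[C@H](C/C(C)=C\CC=O)O1 | intermediate
17 | twelve-membered (1(10)Z,3Z) macrolactone fused to the silaketal ring (6S) | C/C1=C/C/C=C(C)\C[C@H]2C=C(COC1=O)CO[Si](C(C)C)(C(C)C)O2 | intermediate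
18 | twelve-membered allyl dienyl ether fused to the silaketal ring (6S) | C/C1=C/C/C=C(C)\C[C@H]2C=C(COC1=C)CO[Si](C(C)C)(C(C)C)O2 | intermediate
19 | macrocyclic dienyl ether diol (6S, 7(11)E) | C/C1=C/C/C=C(C)\C[C@H](O)/C=C(\CO)COC1=C | intermediate
20 | macrocyclic lactol | C/C1=C/C/C=C(C)\C[C@H]2C=C(COC1=C)C(O)O2 | intermediate
21 | α,γ-bridged butenolide, twelve-membered allyl dienyl ether (6S) | C/C1=C/C/C=C(C)\C[C@H]2C=C(COC1=C)C(=O)O2 | intermediate
22 | (6S,7S)-9-oxogermacra-1(10)Z,3Z,11(13)-trien-12,6-olide | C=C1C(=O)O[C@H]2C/C(C)=C\C/C=C(/C)C(=O)C[C@@H]12 | intermediate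
23 | potassium C8=C9 enolate of 22 (drawn ring-cis) | C=C1C(=O)O[C@H]2C/C(C)=C\C/C=C(/C)\C([O-])=C/[C@@H]12.[K+] | intermediate
24 | (6S,7R,8R)-8-hydroxy-9-oxogermacra-1(10)Z,3Z,11(13)-trien-12,6-olide | C=C1C(=O)O[C@H]2C/C(C)=C\C/C=C(/C)C(=O)[C@H](O)[C@@H]12 | intermediate
25 | (6S,7R,8R,9S)-8,9-dihydroxygermacra-1(10)Z,3Z,11(13)-trien-12,6-olide | C=C1C(=O)O[C@H]2C/C(C)=C\C/C=C(/C)[C@H](O)[C@H](O)[C@@H]12 | intermediate
26 | 9-O-acetyl derivative of 25 | C=C1C(=O)O[C@H]2C/C(C)=C\C/C=C(/C)[C@H](OC(C)=O)[C@H](O)[C@@H]12 | intermediate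
27 | tiglic acid | C/C=C(\C)C(=O)O | starting material
28 | (E)-2-methylbut-2-en-1-ol | C/C=C(\C)CO | intermediate
29 | [(2R,3R)-2,3-dimethyloxiran-2-yl]methanol | OC[C@@]1(C)O[C@@H]1C | intermediate
30 | (2S,3R)-2,3-dimethyloxirane-2-carboxylic acid | OC(=O)[C@@]1(C)O[C@@H]1C | intermediate
31 | mixed anhydride of 30 and 2,4,6-trichlorobenzoic acid | O=C(OC(=O)[C@@]1(C)O[C@@H]1C)c1c(Cl)cc(Cl)cc1Cl | intermediate
32 | CNP0188864.1: (6S,7S,8R,9S)-9-acetoxy-8-[(2S,3R)-2,3-epoxy-2-methylbutanoyloxy]germacra-1(10)Z,3Z,11(13)-trien-12,6-olide | C=C1C(=O)O[C@H]2C/C(C)=C\C/C=C(/C)[C@H](OC(C)=O)[C@H](OC(=O)[C@@]3(C)O[C@@H]3C)[C@@H]12 | target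

Total step count: 21.
Longest linear sequence: 16 steps (steps 1–3, 6–17 and 21).

Steps most likely to fail

1. **Step 14.**
   - Risk: the (Z)-2-alkoxydiene may undergo a [1,5]-hydrogen shift from C2 to C8 before the bridged six-centre array is reached, or traces of acid may hydrolyse the dienyl ether.

2. **Step 10.**
   - Risk: the base may move the C3=C4 alkene of the aldehyde into conjugation, the chain ends may oligomerise, or the ring strain may erode the Z-selectivity.
   - Fallback (from 7 back to 17): the olefination is run between two molecules, and the large ring is closed later at silicon and by metathesis. DDQ frees the diol F1. TEMPO/PhI(OAc)2 oxidises only the primary alcohol, giving the hydroxy aldehyde F2. Still–Gennari olefination with pre-formed, doubly deprotonated 11 (KHMDS, 18-crown-6, −78 °C, aldehyde added last) gives the (Z)-enoate diol F3. iPr2SiCl2/imidazole at high dilution bridges O6 and O12 to the 15-membered silaketal F4. Transannular ring-closing metathesis (Grubbs II) then gives 17.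

3. **Step 15.**
   - Risk: the strong base may deprotonate C2 or C7 instead of C8, the enolate may be consumed by Michael addition to the α-methylene lactone, or the facial selectivity may be poor.
   - Fallback (from 22 back to 24): the oxygen is introduced on a neutral, isolated enol derivative. Soft enolisation (TMSOTf, 2,6-lutidine, CH2Cl2, −78 °C) gives the silyl dienol ether F5. A Rubottom-type oxidation with OsO4 (cat.)/NMO at its most electron-rich double bond, followed by loss of silicon on work-up, gives 24.

Further compounds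
F1 | step 10 | (3Z,6S)-4-methylocta-3,7-diene-1,6-diol | C=C[C@@H](O)C/C(C)=C\CCO
F2 | step 10 | (3Z,6S)-6-hydroxy-4-methylocta-3,7-dienal | C=C[C@@H](O)C/C(C)=C\CC=O
F3 | step 10 | 2-(hydroxymethyl)allyl (2Z,5Z,8S)-8-hydroxy-2,6-dimethyldeca-2,5,9-trienoate | C=C[C@@H](O)C/C(C)=C\C/C=C(/C)C(=O)OCC(=C)CO
F4 | step 10 | 15-membered diisopropylsilaketal of F3 | C=C[C@@H]1C/C(C)=C\C/C=C(/C)C(=O)OCC(=C)CO[Si](C(C)C)(C(C)C)O1
F5 | step 15 | C8=C9 trimethylsilyl dienol ether of 22 (drawn ring-cis) | C=C1C(=O)O[C@H]2C/C(C)=C\C/C=C(/C)\C(O[Si](C)(C)C)=C/[C@@H]12
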